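**Plan**

- Retrosynthesis: the C5=C6 enol lactone and C12 carbonyl go back to a furan (O, C6, C7, C11, C12), the two esters to an 8,13-diol, and the 8,10-syn diol to a 9-en-8-one. C2–C3 and O–C1 are then cut together. Last, C10–C1 (Stille), C8–C9 (alkynyl addition) and C5–C6 (furyllithium plus glycidyl epoxide) lead to furan-3,4-diyldimethanol and 2-methylglycidol.
- Enabling feature: the oxolane O/C1/C2/C3/C4 bridges C1 and C4 of the ten-membered carbocycle C1–C10. O–C4–C3 is therefore a β-oxyalkyl three-atom unit (the iodohydrin of a 2,2-disubstituted epoxide) and C1=C2 the free terminus of a dienone, so one radical–polar [3+2] event closes both the carbocycle and the oxygen bridge of the 11-oxabicyclo[6.2.1]undecane.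
- Forward order: furan side chain (C5, C4, C3, C15) → C8 ynone → (Z)-dienone iodohydrin → carbocycle and oxolane in one step → C10–OH and C8–OH → esters → furan to hydroxybutenolide → 5(6)-ene.
- Stereochemistry: C4 and the epoxy-ester carbon both come from (R)-2-methylglycidol; C1 is relayed from C4 by the cis-bridged bicycle; C10 by ligand-controlled conjugate borylation; C8 by 1,3-syn reduction; alkene geometries by the rings.

Key step: step 9

Remark: germacrane numbering of 24 is used for all intermediates (carbocycle C1–C10; C11, C12 (lactone C=O) and C13 (CH2OAc) on C7; C14 on C10; C15 on C4); the furan of the intermediates is O/C6/C7/C11/C12.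
Remark: 1 and 3 are taken as commercial; the (Z)-dienone 12 is assumed to equilibrate freely with any 2H-pyran valence isomer.

**Route**

Step 1
Reactants: 1 (R)-2-methylglycidol
Product: 2 (S)-2-methylglycidyl tosylate
Conditions: TsCl, Et3N, DMAP (cat.), CH2Cl2, 0 °C
Reagents that add atoms: 4-methylbenzenesulfonyl chloride, Cc1ccc(cc1)S(Cl)(=O)=O
Why: Sulfonylation of the primary alcohol leaves the quaternary stereocentre untouched (the descriptor changes only through CIP priorities).

Step 2
Reactants: 3 furan-3,4-diyldimethanol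
Product: 4 [4-(triisopropylsilyloxymethyl)furan-3-yl]methanol
Conditions: NaH (1 equiv), THF, 0 °C; TIPSCl (1 equiv), rt
Reagents that add atoms: chlorotri(propan-2-yl)silane, CC(C)[Si](Cl)(C(C)C)C(C)C
Why: Statistical monosilylation of a symmetric diol through its sparingly soluble monosodium alkoxide.

Step 3
Reactants: 4 [4-(triisopropylsilyloxymethyl)furan-3-yl]methanol; 2 (S)-2-methylglycidyl tosylate
Product: 7 epoxy alcohol [2-{[(2S)-2-methyloxiran-2-yl]methyl}-4-(triisopropylsilyloxymethyl)furan-3-yl]methanol, via dilithiated furan 5 (not isolated), via hydroxy tosylate 6 (not isolated)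
Conditions: n-BuLi (2.2 equiv), THF, −78 → 0 °C; −78 °C, 2 then BF3·OEt2; H2O; K2CO3, MeOH, rt
Reagents that add atoms: none
Why: Alkoxide-directed ortho-lithiation metallates the furan α-carbon next to the CH2OLi group (future C6), BF3-assisted epoxide opening by the aryllithium occurs at the unsubstituted ring CH2 of 2 (future C5), and base closes the new epoxide by 3-exo-tet displacement of tosylate, so the glycidol stereocentre becomes C4 without any of its bonds being broken.

Step 4
Reactants: 7 epoxy alcohol
Product: 8 epoxy aldehyde 2-{[(2S)-2-methyloxiran-2-yl]methyl}-4-(triisopropylsilyloxymethyl)furan-3-carbaldehyde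
Conditions: MnO2 (excess), CH2Cl2, rt
Reagents that add atoms: none
Why: MnO2 oxidation of a heteroaryl carbinol stops at the aldehyde and tolerates the epoxide and silyl ether.

Step 5
Reactants: 8 epoxy aldehyde
Product: 9 propargylic alcohol 1-[2-{[(2S)-2-methyloxiran-2-yl]methyl}-4-(triisopropylsilyloxymethyl)furan-3-yl]but-2-yn-1-ol (both C8 epimers)
Conditions: CH3C≡CMgBr, THF, −78 → 0 °C; H2O
Reagents that add atoms: prop-1-yn-1-ylmagnesium bromide, CC#C[Mg]Br
Why: Grignard addition to the aldehyde is much faster than attack on the hindered 2,2-disubstituted epoxide; the C8 carbinol is formed as a mixture because it is oxidised in the next step.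

Step 6
Reactants: 9 propargylic alcohol
Product: 10 ynone 1-[2-{[(2S)-2-methyloxiran-2-yl]methyl}-4-(triisopropylsilyloxymethyl)furan-3-yl]but-2-yn-1-one
Conditions: MnO2 (excess), CH2Cl2, rt
Reagents that add atoms: none
Why: MnO2 oxidation of a doubly activated (propargylic and furylic) secondary alcohol.

Step 7
Reactants: 10 ynone
Product: 11 (2Z)-1-{2-[(2S)-2-hydroxy-3-iodo-2-methylpropyl]-4-(triisopropylsilyloxymethyl)furan-3-yl}-3-iodobut-2-en-1-one
Conditions: LiI (3 equiv), AcOH (3 equiv), MeCN, rt
Reagents that add atoms: lithium iodide, [Li+].[I-]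
Why: LiI/AcOH adds HI anti across the ynone (conjugate hydroiodination) to give the (Z)-β-iodoenone and, in the same pot, opens the epoxide by SN2 attack of iodide at its CH2 (C3), leaving C4 untouched.

Step 8
Reactants: 11 iodoenone iodohydrin
Product: 12 (2Z)-1-{2-[(2S)-2-hydroxy-3-iodo-2-methylpropyl]-4-(triisopropylsilyloxymethyl)furan-3-yl}-3-methylpenta-2,4-dien-1-one
Conditions: CH2=CHSnBu3, Pd2(dba)3 (2.5 mol %), AsPh3, CuI (cat.), NMP, rt, dark
Reagents that add atoms: tributyl(ethenyl)stannane, C=C[Sn](CCCC)(CCCC)CCCC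
Why: Stille coupling of the reactive β-iodoenone with retention of alkene geometry gives the (Z)-dienone (C1 cis to C8), while the neopentyl-type C3 iodide does not undergo thermal oxidative addition in the dark.

Step 9
Reactants: 12 (Z)-dienone iodohydrin
Product: 13 tricyclic furano-enone (1S,4R,9Z)-1,4-epoxy-13-(triisopropylsilyloxy)-6,12-epoxygermacra-6,9,11-trien-8-one
Conditions: Pd(PPh3)4 (10 mol %), Xantphos (12 mol %), 2,4,6-collidine (2 equiv), PhH (1 mM, slow addition of 12), 450 nm LEDs, rt
Reagents that add atoms: none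
Why: Proposed new method: blue-light excitation of zerovalent palladium–Xantphos abstracts iodine from C3 of 12 (a neopentyl-type iodide with no β-hydrogen), the nucleophilic β-hydroxyalkyl radical adds to C2, the unsubstituted δ-terminus of the (Z)-dienone, the delocalised C1/C9 radical recombines with monovalent palladium to an acyl-substituted π-allyl (O-bound dienolate) complex, and the C4 hydroxyl attacks C1 while collidine takes up HI and zerovalent palladium is returned. The closest known reaction types are the visible-light palladium-catalysed radical–polar crossover 1,2-carbofunctionalisation of 1,3-dienes with alkyl iodides and the Larock heteroannulation of dienes, neither of which has been used to close a medium ring through a tethered tertiary alcohol. The ten-membered carbocycle closes by 10-endo-trig radical addition (C3 to C2) and the oxolane by 5-exo allylic substitution (oxygen on C4 to C1). C1 is the only new stereocentre and is set by C4 through the ring, because only the cis-2,5-bridged 11-oxabicyclo[6.2.1]undecane can form and the allylpalladium can reach it by π–σ–π equilibration, which also leaves the 9,10-alkene Z. The step needs attack at C2 instead of C9 or C10 and C–O closure instead of β-hydride loss: C2 is the only unsubstituted acceptor carbon and carries the largest LUMO coefficient, five of the ten ring atoms stay sp2 (furan, ketone, alkene) and C4 is gem-disubstituted so that transannular strain and entropy cost are low, and the hydroxyl sits 1,4 to the electrophilic allyl terminus.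

Step 10
Reactants: 13 tricyclic furano-enone
Product: 15 β-hydroxy ketone (1S,4R,10R)-1,4-epoxy-10-hydroxy-13-(triisopropylsilyloxy)-6,12-epoxygermacra-6,11-dien-8-one, via tertiary boronate 14 (not isolated)
Conditions: CuCl (10 mol %), (R,R)-QuinoxP* (12 mol %), NaOt-Bu (15 mol %), B2pin2 (1.3 equiv), MeOH (2 equiv), THF, rt; then NaBO3·4H2O, THF/H2O, rt
Reagents that add atoms: sodium perborate, [Na+].[O-]OB=O
Why: Copper-catalysed conjugate borylation of the β,β-disubstituted enone should put boron on C10 from its Re face (priorities C1 > C9 > C14), the ligand antipode being the one that reinforces the substrate's own preference, and perborate oxidation replaces boron by hydroxyl with retention to give the 10R carbinol.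

Step 11
Reactants: 15 β-hydroxy ketone
Product: 16 syn-diol (1S,4R,8S,10R)-1,4-epoxy-13-(triisopropylsilyloxy)-6,12-epoxygermacra-6,11-diene-8,10-diol
Conditions: Et2BOMe (1.2 equiv), THF/MeOH, −78 °C; NaBH4; MeOH co-evaporation
Reagents that add atoms: none
Why: Narasaka–Prasad reduction: external hydride attacks the diethylboron chelate of the β-hydroxy ketone to give the 1,3-syn diol, which sets C8 as S relative to C10.

Step 12
Reactants: 1 (R)-2-methylglycidol
Product: 17 (2S)-2-methyloxirane-2-carboxylic acid
Conditions: RuCl3 (cat.), NaIO4, MeCN/EtOAc/H2O, 0 °C → rt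
Reagents that add atoms: water, O
Why: Catalytic RuO4 oxidation of the primary alcohol to the acid does not touch the quaternary stereocentre; the descriptor changes from R to S only because the CIP priorities change.

Step 13
Reactants: 16 syn-diol; 17 (2S)-2-methyloxirane-2-carboxylic acid
Product: 18 C8 ester (1S,4R,8S,10R)-10-hydroxy-13-(triisopropylsilyloxy)-1,4-epoxy-6,12-epoxygermacra-6,11-dien-8-yl (2S)-2-methyloxirane-2-carboxylate
Conditions: DCC, DMAP (cat.), CH2Cl2, 0 °C → rt
Reagents that add atoms: none
Why: Steglich esterification acylates the secondary C8 hydroxyl while the tertiary C10 hydroxyl does not react.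

Step 14
Reactants: 18 C8 ester
Product: 19 primary alcohol (13-hydroxy C8 ester)
Conditions: Bu4NF, AcOH (1:1), THF, 0 °C → rt
Reagents that add atoms: none
Why: Buffered fluoride desilylation frees the primary C13 alcohol without acyl migration or opening of the electron-poor epoxide.

Step 15
Reactants: 19 primary alcohol
Product: 20 furan acetate (13-acetoxy C8 ester)
Conditions: Ac2O, pyridine, CH2Cl2, 0 °C
Reagents that add atoms: acetic anhydride, CC(=O)OC(C)=O
Why: Acetylation of the only primary alcohol; the tertiary C10 hydroxyl is inert under these conditions.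

Step 16
Reactants: 20 furan acetate
Product: 22 hydroxybutenolide (6-hydroxy-6,12-olide; C6 hemiketal), via furan endoperoxide 21 (not isolated)
Conditions: O2, tetraphenylporphyrin (cat.), visible light, CH2Cl2, −78 °C; i-Pr2NEt, −78 °C → rt
Reagents that add atoms: dioxygen, O=O
Why: [4+2] cycloaddition of singlet oxygen across C6/C12 of the furan followed by base-induced Kornblum–DeLaMare fragmentation gives the C12 lactone carbonyl and the C6 hemiketal, the regiochemistry being fixed because only C12 bears a hydrogen.

Step 17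
Reactants: 22 hydroxybutenolide
Product: 24 target CNP0142137.1, via hemiketal acetate 23 (not isolated)
Conditions: Ac2O (1.5 equiv), Et3N, DMAP (cat.), CH2Cl2, 0 °C → rt
Reagents that add atoms: none
Why: O-Acylation of the acidic hemiketal (pseudo-acid) hydroxyl and base-induced loss of acetic acid across C6–C5 (enol-lactone formation) should give the 5(6)-ene, whose geometry (C4 cis to C7) is dictated by the ten-membered ring.

**Compound list**

1 | (R)-2-methylglycidol, [(2R)-2-methyloxiran-2-yl]methanol | OC[C@]1(C)CO1 | starting material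
2 | [(2S)-2-methyloxiran-2-yl]methyl 4-methylbenzenesulfonate | Cc1ccc(cc1)S(=O)(=O)OC[C@]1(C)CO1 | intermediate
3 | furan-3,4-diyldimethanol | OCc1cocc1CO | starting material
4 | [4-(triisopropylsilyloxymethyl)furan-3-yl]methanol | OCc1cocc1CO[Si](C(C)C)(C(C)C)C(C)C | intermediate
5 | C6-lithiated lithium alkoxide of 4 | [Li]OCc1c([Li])occ1CO[Si](C(C)C)(C(C)C)C(C)C | intermediate (not isolated)
6 | (2S)-2-hydroxy-3-[3-(hydroxymethyl)-4-(triisopropylsilyloxymethyl)furan-2-yl]-2-methylpropyl tosylate | OCc1c(C[C@@](O)(C)COS(=O)(=O)c2ccc(C)cc2)occ1CO[Si](C(C)C)(C(C)C)C(C)C | intermediate (not isolated)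
7 | [2-{[(2S)-2-methyloxiran-2-yl]methyl}-4-(triisopropylsilyloxymethyl)furan-3-yl]methanol | OCc1c(C[C@@]2(C)CO2)occ1CO[Si](C(C)C)(C(C)C)C(C)C | intermediate
8 | 2-{[(2S)-2-methyloxiran-2-yl]methyl}-4-(triisopropylsilyloxymethyl)furan-3-carbaldehyde | O=Cc1c(C[C@@]2(C)CO2)occ1CO[Si](C(C)C)(C(C)C)C(C)C | intermediate
9 | 1-[2-{[(2S)-2-methyloxiran-2-yl]methyl}-4-(triisopropylsilyloxymethyl)furan-3-yl]but-2-yn-1-ol, both C8 epimers | CC#CC(O)c1c(C[C@@]2(C)CO2)occ1CO[Si](C(C)C)(C(C)C)C(C)C | intermediate
10 | 1-[2-{[(2S)-2-methyloxiran-2-yl]methyl}-4-(triisopropylsilyloxymethyl)furan-3-yl]but-2-yn-1-one | CC#CC(=O)c1c(C[C@@]2(C)CO2)occ1CO[Si](C(C)C)(C(C)C)C(C)C | intermediate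
11 | (2Z)-1-{2-[(2S)-2-hydroxy-3-iodo-2-methylpropyl]-4-(triisopropylsilyloxymethyl)furan-3-yl}-3-iodobut-2-en-1-one | C/C(I)=C/C(=O)c1c(C[C@@](O)(C)CI)occ1CO[Si](C(C)C)(C(C)C)C(C)C | intermediate
12 | (2Z)-1-{2-[(2S)-2-hydroxy-3-iodo-2-methylpropyl]-4-(triisopropylsilyloxymethyl)furan-3-yl}-3-methylpenta-2,4-dien-1-one | C=C/C(C)=C\C(=O)c1c(C[C@@](O)(C)CI)occ1CO[Si](C(C)C)(C(C)C)C(C)C | intermediate
13 | (1S,4R,9Z)-1,4-epoxy-13-(triisopropylsilyloxy)-6,12-epoxygermacra-6,9,11-trien-8-one (furan-fused 11-oxabicyclo[6.2.1]undecenone) | CC(C)[Si](C(C)C)(C(C)C)OCc1coc2c1C(=O)/C=C(C)\[C@@H]1CC[C@](C)(C2)O1 | intermediate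
14 | 10-(pinacolboryl) ketone, boron in the position of the later 10R hydroxyl (10S by CIP), 1S,4R | CC(C)[Si](C(C)C)(C(C)C)OCc1coc2c1C(=O)C[C@@](C)(B3OC(C)(C)C(C)(C)O3)[C@@H]4CC[C@](C)(C2)O4 | intermediate (not isolated)
15 | (1S,4R,10R)-1,4-epoxy-10-hydroxy-13-(triisopropylsilyloxy)-6,12-epoxygermacra-6,11-dien-8-one | CC(C)[Si](C(C)C)(C(C)C)OCc1coc2c1C(=O)C[C@@](C)(O)[C@@H]3CC[C@](C)(C2)O3 | intermediate
16 | (1S,4R,8S,10R)-1,4-epoxy-13-(triisopropylsilyloxy)-6,12-epoxygermacra-6,11-diene-8,10-diol | CC(C)[Si](C(C)C)(C(C)C)OCc1coc2c1[C@@H](O)C[C@@](C)(O)[C@@H]3CC[C@](C)(C2)O3 | intermediate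
17 | (2S)-2-methyloxirane-2-carboxylic acid | OC(=O)[C@]1(C)CO1 | intermediate
18 | 8-O-[(2S)-2-methyloxirane-2-carbonyl] ester of 16 | CC(C)[Si](C(C)C)(C(C)C)OCc1coc2c1[C@@H](OC(=O)[C@]3(C)CO3)C[C@@](C)(O)[C@@H]4CC[C@](C)(C2)O4 | intermediate
19 | 13-hydroxy furan, 8-O-[(2S)-2-methyloxirane-2-carbonyl], 10-OH (1S,4R,8S,10R) | OCc1coc2c1[C@@H](OC(=O)[C@]3(C)CO3)C[C@@](C)(O)[C@@H]4CC[C@](C)(C2)O4 | intermediate
20 | 13-acetoxy furan, 8-O-[(2S)-2-methyloxirane-2-carbonyl], 10-OH (1S,4R,8S,10R) | CC(=O)OCc1coc2c1[C@@H](OC(=O)[C@]3(C)CO3)C[C@@](C)(O)[C@@H]4CC[C@](C)(C2)O4 | intermediate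
21 | 6,12-endoperoxide of furan 20 | CC(=O)OCC1=C2[C@@H](OC(=O)[C@]3(C)CO3)C[C@@](C)(O)[C@@H]4CC[C@](C)(CC25OOC1O5)O4 | intermediate (not isolated)
22 | 6-hydroxy-7(11)-en-6,12-olide (C6 hemiketal, either epimer), otherwise as 24 | CC(=O)OCC1=C2[C@@H](OC(=O)[C@]3(C)CO3)C[C@@](C)(O)[C@@H]4CC[C@](C)(CC2(O)OC1=O)O4 | intermediate
23 | 6-acetoxy-7(11)-en-6,12-olide (hemiketal acetate of 22) | CC(=O)OCC1=C2[C@@H](OC(=O)[C@]3(C)CO3)C[C@@](C)(O)[C@@H]4CC[C@](C)(CC2(OC(C)=O)OC1=O)O4 | intermediate (not isolated)
24 | CNP0142137.1: (1S,4R,5E,8S,10R)-13-acetoxy-1,4-epoxy-10-hydroxy-8-[(2S)-2-methyloxirane-2-carbonyloxy]germacra-5,7(11)-dien-6,12-olide | CC(=O)OCC1=C2/C(=C\[C@@]3(C)CC[C@H](O3)[C@](C)(O)C[C@@H]2OC(=O)[C@]2(C)CO2)OC1=O | target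

**Step count and risks**

Total: 17 steps. Longest linear sequence: 15 steps (steps 2–11 and 13–17, from 3); steps 1 and 12 are side preparations from 1.

Steps most likely to fail: step 9, step 10, step 3.

Step 9. Possible failure: the radical/monovalent-palladium pair may collapse with β-hydroxide elimination (deoxygenation to the methallyl furan), intermolecular addition may outrun the 10-endo closure, or the allyl complex may lose a β-hydride before the C4 hydroxyl closes the oxolane. The fallback separates ring closure from ether formation with known chemistry; it sets out from 12 and comes back at 13. Tris(trimethylsilyl)silane and AIBN, added by syringe pump to 12 in refluxing benzene at high dilution, should effect the hydride-terminated 10-endo radical macrocyclisation (Giese addition, hydrogen delivered to C9) and give the ten-membered β,γ-unsaturated hydroxy ketone F1. Me3SiOTf/Et3N would convert it into the bis-silyl compound F2 (C8 silyl dienol ether, C4 silyl ether). NBS should brominate the dienol ether at its γ-carbon (C1) to the bromo enone F3, and Bu4NF would then free the C4 alkoxide, which displaces the allylic bromide (5-exo-tet; an α-bromo isomer would converge by SN2′) to give 13.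

Step 10. Possible failure: the boryl-copper species may not add to the hindered, ring-constrained β,β-disubstituted enone, or may add without facial discrimination. The fallback sets out from 13 and comes back at 15. Weitz–Scheffer epoxidation (t-BuOOH, DBU, CH2Cl2), in which the hydroperoxide anion adds to C10 under substrate control, should give the cis-epoxy ketone F4. Reductive opening of its Cα–O bond (C9–O) with SmI2 in THF/MeOH at −90 °C would then give the β-hydroxy ketone 15.

Step 3. Possible failure: metalation may occur at the other α-position (C12) or with silyl migration, and BF3 may induce rearrangement of the glycidyl epoxide instead of clean C6 alkylation. The fallback changes the directing group; it sets out from 4 and comes back at 7. TEMPO/NaClO2 with catalytic NaOCl would oxidise 4 to the furoic acid F5. Two equivalents of LDA should then give the carboxylate-directed C6 lithiation; BF3·OEt2-assisted opening of 2 at its ring CH2 followed by K2CO3/MeOH closure would give the epoxy acid F6, and BH3·SMe2 at 0 °C would reduce the acid to 7.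

Further compounds
F1 | step 9 | (4R)-4-hydroxy-13-(triisopropylsilyloxy)-6,12-epoxygermacra-1(10),6,11-trien-8-one (ten-membered hydroxy ketone, 1(10)-alkene geometry as formed) | CC(C)[Si](C(C)C)(C(C)C)OCc1coc2c1C(=O)CC(C)=CCC[C@@](C)(O)C2
F2 | step 9 | bis(trimethylsilyl) derivative of F1 (C8 silyl dienol ether, C4 silyl ether) | CC(C)[Si](C(C)C)(C(C)C)OCc1coc2c1C(O[Si](C)(C)C)=CC(C)=CCC[C@@](C)(O[Si](C)(C)C)C2
F3 | step 9 | 1-bromo-9-en-8-one C4 trimethylsilyl ether (C1 epimers) | CC(C)[Si](C(C)C)(C(C)C)OCc1coc2c1C(=O)C=C(C)C(Br)CC[C@@](C)(O[Si](C)(C)C)C2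
F4 | step 10 | 9,10-cis-epoxy ketone of 13 (epoxide oxygen in the position of the 10R hydroxyl) | CC(C)[Si](C(C)C)(C(C)C)OCc1coc2c1C(=O)[C@H]3O[C@@]3(C)[C@@H]4CC[C@](C)(C2)O4
F5 | step 3 | 4-(triisopropylsilyloxymethyl)furan-3-carboxylic acid | OC(=O)c1cocc1CO[Si](C(C)C)(C(C)C)C(C)C
F6 | step 3 | 2-{[(2S)-2-methyloxiran-2-yl]methyl}-4-(triisopropylsilyloxymethyl)furan-3-carboxylic acid | OC(=O)c1c(C[C@@]2(C)CO2)occ1CO[Si](C(C)C)(C(C)C)C(C)C
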